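Count the first product per reagent charged before touching this flask.

in all of them: substrate 1.9 M

| run | reagent | temperature | remark | time |
|---|---|---|---|---|
| noon | 1 equiv | 0 °C | the very flask that is asked about, followed so far |  |
| dusk | 1 equiv | −5 °C | run made earlier |  |
| flask | 1.00 equiv | 0 °C |  | 3.0 min |

| run | time / min | first product / % |
|---|---|---|
| noon | 0.417 | 13.8 |
| noon | 0.833 | 20.2 |
| noon | 1.33 | 23.0 |
| noon | 1.50 | 24.5 |
| noon | 2.00 | 24.8 |
| noon | 2.50 | 25.7 |
| noon | 3.00 | 26.0 |
| dusk | 0.417 | 10.3 |
| dusk | 0.833 | 16.5 |
| dusk | 1.33 | 20.9 |
| dusk | 1.50 | 21.5 |
| dusk | 2.00 | 22.5 |
| dusk | 2.50 | 24.7 |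
| dusk | 3.00 | 25.2 |

(standard deviation of a reading: 0.5 percentage points)

- removed first product is counted in

- teal: at 3.0 min raise the temperature by 15 K, then wait 3.0 min
- red: change nothing and wait 3.0 min more
- blue: at 3.0 min take out 90% of the first product then present, then wait 3.0 min

* first product, in percent of the substrate first charged, at 3.0 min
* the option that brings most further first product ("none" if no option brings more than 2 percentage points) (teal / red / blue / none)
* first product present, with what was taken out counted in, in percent of the substrate first charged, after teal
* first product present, with what was taken out counted in, in percent of the substrate first charged, after blue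

The noon run is the flask asked about, and the dusk run has the same charge at −5 °C instead of 0 °C. The dusk run trails the noon run by 3.5 percentage points at 0.417 min but by 0.8 points at 3.00 min, against a scatter of 0.5 points on each reading. In the noon run the rate of gain falls by a factor of about 33.1 between the first reading and the stretch after 1.50 min, a rough figure, with the late slope resting on few readings. If substrate and reagent simply met one to one, using up a quarter of each would cut the rate by a factor of 1.83. So the noon flask slows far more than that, and I read it as reagent going somewhere other than into first product. The two runs end closer together than they began, and I read their slowing as tied to the reagent charge they share.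

So I freeze one number. The noon run gives 0.260 for the yield on reagent, the first product at the last reading, as a share of the substrate, per equivalent of reagent charged. The dusk run gives 0.252. I expect 26.0% in the flask at 3.0 min, and at this yield I reckon that reagent able to work is used at about 3.85 times the first product gained. These readings do not show how much of that there is.

The forecast gives 26% (from 25.4% to 26.6%) and picks blue, with 26.8% after teal and 37% after blue, holding that “the product itself caps its own level, so removing it should help”.

    reagent + first product → over-reaction product (k = 0.00420 L mol⁻¹ s⁻¹, Ea = 49.0 kJ mol⁻¹)
    reagent + first product → double product (k = 2.60 × 10⁻⁴ L mol⁻¹ s⁻¹, Ea = 71.0 kJ mol⁻¹)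
    reagent ⇌ dormant form (K = 18.0, k = 0.0150 s⁻¹, Ea = 69.0 kJ mol⁻¹, ΔH = −54.0 kJ mol⁻¹)
    reagent + double product → triple product (k = 0.00870 L mol⁻¹ s⁻¹, Ea = 58.0 kJ mol⁻¹)
    substrate + reagent → first product (k = 0.00460 L mol⁻¹ s⁻¹, Ea = 53.0 kJ mol⁻¹)
    (constants at 0 °C)

The flask gives 26.3%, and teal brings the most: 35.5%, a gain of 9.1 points, against 1.5 points for red and 2.6 points for blue, which ends at 28.9%. At 3.00 min the free reagent is 3.48% of its charge, while the dormant form, its resting state, holds 58.9%. At my yield the teal gain costs 35.2% of the charge, more than stands free and less than the dormant form holds. For the flask with 0.600 equiv of reagent the yield gives 15.6%, and that flask stands at 18.3%.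

(Readings and results stem from a simulated flask with made-up constants; scatter was added.)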